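The data stem from a simulated flask from invented constants.

As the chemist on these flasks I had two earlier runs and three recipes. The proposed steps were that substrate and reagent form intermediate reversibly, that intermediate gives product and released group reversibly, and that released group ties up more substrate as idle adduct.

the same everywhere: substrate 0.30 M
- beta: reagent 1.5 equiv; run made earlier
- zeta: reagent 2 equiv; run made earlier
- north-west: reagent 1.10 equiv; time 2.0 d
- north: reagent 1.40 equiv; time 2.0 d
- south: reagent 1.80 equiv; time 2.0 d

| run | time / h | substrate / % | product / % |
|---|---|---|---|
| beta | 2.00 | 85 | 0 |
| beta | 4.00 | 73 | 0 |
| beta | 10.0 | 59 | 5 |
| beta | 25.0 | 36 | 14 |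
| zeta | 2.00 | 81 | 0 |
| zeta | 4.00 | 66 | 3 |
| zeta | 10.0 | 50 | 7 |
| zeta | 25.0 | 32 | 11 |

(standard deviation of a reading: 2 percentage points)

* part of the substrate that has reacted at the end, north-west
* part of the substrate that has reacted at the end, north
* part of the substrate that has reacted at the end, south
* what raising the equivalents of reagent from its lowest to its highest value here does to the part of the substrate that has reacted (changes below 5 percentage points count as none) (it rises / no change / it falls)

- amounts and yields of released group count idle adduct too
- steps that have been proposed: substrate + reagent <-> intermediate; intermediate <-> product + released group; substrate + released group <-> idle adduct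
- what has gone from substrate into another species counts as reacted, even if it can come back

I assumed the idle adduct equal to the product, so intermediate is what remains of the charge after substrate, product and idle adduct, and reagent is bound in intermediate and product. At the last beta reading that made intermediate 36.0% and free reagent 0.300 M. Intermediate over substrate times free reagent, my binding quotient (the mass-action quotient of the first step), read 3.33 L mol⁻¹, and zeta read 3.35 L mol⁻¹. The late beta product slope over that intermediate gave a drain of 0.0167 h⁻¹, so over 2.0 d I took product as 0.800 of the intermediate.

For north-west, reagent as charged gave 74.1% reacted. Putting that answer back, with the reagent it had used, gave 60.4%, and further rounds closed in on 63.3%. The same reckoning gave 70.4% for north and 76.7% for south.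

The forecast, holding that “the first step is reversing”, said 63%, 72% and 78%, with the trend it rises. That was level with mine at north-west and a little higher at north and south .

The flasks gave 62.6%, 71.0% and 78.8%: it rises, by 16 percentage points.

    substrate + reagent ⇌ intermediate (K = 3.30 L mol⁻¹, k = 0.180 L mol⁻¹ h⁻¹)
    intermediate ⇌ product + released group (K = 0.210 M, k = 0.0160 h⁻¹)
    substrate + released group ⇌ idle adduct, settled at all times (K = 500 L mol⁻¹)

South ended 16 points above north-west because of the difference in equivalents of reagent: the neighbour of south charged with 1.10 equiv gives 62.6%, against 78.8% in south. With the backward run from intermediate to substrate and reagent removed, that gap shrinks to 5.3 points. The quotient measures that backward run: the north-west end state reads 3.10 L mol⁻¹ against 3.33 L mol⁻¹. In the neighbour of south with 3.10 equiv, the end product 31.9% and free reagent 81% of its charge, put into the quotient, give substrate 10.4%, and that flask holds 10.2%.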